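## Retrosynthetic overview
1. 15 ⇒ 14: the C4 methylene comes from hydride opening of the benzylic C–O bond of a (6aR,11aR)-pterocarpan. C6a becomes C3 unchanged.
2. 14 ⇒ 4 + 12, in one flask. Ring C (pyran) forms by gold-catalysed 6-endo hydroarylation. Ring D (dihydrofuran) then forms by an enantioselective palladium oxyarylation that makes C3–C1', C4–O and both stereocentres.
3. 4 ⇒ 2 ⇒ 1: the C2v symmetry of 2,6-dihydroxy-4-methoxybenzaldehyde fixes the 5-OMe/7-OH/8-CHO pattern, so no late formylation is needed.
4. 12 ⇒ 5: two directed lithiations of resorcinol bis-MOM ether place the prenyl group between the oxygens and the iodine next to one of them.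
5. Ring order: C, then D in the same operation. D is opened again in the last step.

Assumption: the descriptor in the target SMILES corresponds to (3R) by CIP analysis. Which ligand antipode gives (6aR,11aR)-14 is settled by one test run, since both antipodes are sold.

## Route

Step 1
Reactants: 1 2,4,6-trihydroxybenzaldehyde
Product: 2 2,6-dihydroxy-4-methoxybenzaldehyde
Conditions: MeI (1.0 equiv), K2CO3 (1.0 equiv), acetone, 0 °C to rt
Reagents that add atoms: iodomethane, CI
Why: The 4-OH lies para to the formyl group and is not held in a hydrogen bond, so it is the most acidic and is alkylated first (chemoselective Williamson ether synthesis), giving a C2v-symmetric arene.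

Step 2
Reactants: 2 2,6-dihydroxy-4-methoxybenzaldehyde, 3 propargyl bromide
Product: 4 2-hydroxy-4-methoxy-6-(prop-2-yn-1-yloxy)benzaldehyde
Conditions: K2CO3 (1.1 equiv), acetone, 50 °C
Reagents that add atoms: none
Why: In this Williamson ether synthesis the two hydroxyls are equivalent, and after the first alkylation the remaining one is chelated to the aldehyde and reacts much more slowly, so the mono-ether is obtained.

Step 3
Reactants: 5 resorcinol
Product: 6 1,3-bis(methoxymethoxy)benzene
Conditions: NaH (2.2 equiv), MOMCl (2.2 equiv), DMF, 0 °C to rt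
Reagents that add atoms: chloromethyl methyl ether, COCCl
Why: Double O-alkylation of the bis-phenoxide installs two acetal groups that both protect the phenols and direct the lithiations that follow.

Step 4
Reactants: 6 1,3-bis(methoxymethoxy)benzene, 7 prenyl bromide
Product: 9 1,3-bis(methoxymethoxy)-2-(3-methylbut-2-en-1-yl)benzene, via aryllithium 8 (not isolated)
Conditions: n-BuLi (1.1 equiv), THF, 0 °C to rt; CuI (10 mol %), then 7, −78 °C to rt
Reagents that add atoms: none
Why: Directed ortho-metalation removes the proton flanked by both OMOM groups, and the copper-assisted SN2 reaction with prenyl bromide puts the prenyl group between the two oxygens without allylic transposition.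

Step 5
Reactants: 9 1,3-bis(methoxymethoxy)-2-(3-methylbut-2-en-1-yl)benzene
Product: 12 4-iodo-2-(3-methylbut-2-en-1-yl)benzene-1,3-diol, via aryllithium 10 (not isolated), via MOM iodide 11 (not isolated)
Conditions: s-BuLi (1.1 equiv), TMEDA, THF, −78 °C; ICH2CH2I, −78 °C to rt; short aqueous wash, crude into MeOH, p-TsOH·H2O (0.2 equiv), 40 °C
Reagents that add atoms: 1,2-diiodoethane, ICCI
Why: A second directed ortho-metalation takes the remaining position next to an OMOM group, 1,2-diiodoethane transfers iodine with loss of ethene, and acid-catalysed acetal exchange with methanol frees both phenols under conditions that prenylated phenols tolerate.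

Step 6
Reactants: 4 2-hydroxy-4-methoxy-6-(prop-2-yn-1-yloxy)benzaldehyde, 12 4-iodo-2-(3-methylbut-2-en-1-yl)benzene-1,3-diol
Product: 14 (6aR,11aR)-3,9-dihydroxy-1-methoxy-10-(3-methylbut-2-en-1-yl)-6a,11a-dihydro-6H-benzofuro[3,2-c]chromene-4-carbaldehyde, via chromene 13 (not isolated)
Conditions: [Au{P(t-Bu)2(2-biphenylyl)}(NCMe)]SbF6 (2 mol %), 1,2-dichloroethane, 40 °C; then into the same flask 12, Pd2(dba)3 (2.5 mol %), (S)-t-Bu-PHOX (6 mol %), Ag2CO3 (1.2 equiv), acetone, 50 °C
Reagents that add atoms: none
Why: Proposed new method: monovalent gold activates the alkyne of 4 for 6-endo hydroarylation at the only free ortho carbon (the known aryl propargyl ether to 2H-chromene cyclisation), then the aryl–palladium species formed from 12 and zerovalent palladium adds syn across C3=C4 of 13 (aryl to C3, palladium to benzylic C4, no syn β-hydrogen available) and the neighbouring phenoxide closes C4–O by inner-sphere reductive elimination, which can only give the cis-fused pterocarpan; the racemic Heck-type oxyarylation of 2H-chromenes by 2-iodophenols is the closest known reaction, and the new element is a chiral P,N ligand on cationic divalent palladium that makes the migratory insertion face-selective, as in the asymmetric intermolecular Heck reaction and the asymmetric Heck/Tsuji–Trost annulation of 2-halophenols, so that C6a and C11a are set together as (6aR,11aR).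

Step 7
Reactants: 14 (6aR,11aR)-3,9-dihydroxy-1-methoxy-10-(3-methylbut-2-en-1-yl)-6a,11a-dihydro-6H-benzofuro[3,2-c]chromene-4-carbaldehyde
Product: 15 (3R)-3-[2,4-dihydroxy-3-(3-methylbut-2-en-1-yl)phenyl]-7-hydroxy-5-methoxy-3,4-dihydro-2H-chromene-8-carbaldehyde
Conditions: Hantzsch ester (diethyl 2,6-dimethyl-1,4-dihydropyridine-3,5-dicarboxylate, 1.5 equiv), (PhO)2P(O)OH (20 mol %), toluene, 50 °C
Reagents that add atoms: none
Why: Proposed new method: the phosphoric acid ionises the benzylic C11a–O bond, which is flanked by two ortho oxygens and a para hydroxyl, to a para-quinone methide that takes hydride at C4 from the Hantzsch ester, an ionic and biomimetic version of the known hydrogenolysis of pterocarpans to 2'-hydroxyisoflavans and closely related to known transfer hydrogenations of quinone methides; C6a is not involved and becomes (3R)-C3, while the chelated aldehyde, the prenyl alkene and the primary aryl ether O1–C2 are inert to this hydride donor.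

## Compound list
1 | 2,4,6-trihydroxybenzaldehyde | Oc1cc(O)c(C=O)c(O)c1 | starting material
2 | 2,6-dihydroxy-4-methoxybenzaldehyde | COc1cc(O)c(C=O)c(O)c1 | intermediate
3 | propargyl bromide (3-bromoprop-1-yne) | C#CCBr | starting material
4 | 2-hydroxy-4-methoxy-6-(prop-2-yn-1-yloxy)benzaldehyde | COc1cc(O)c(C=O)c(OCC#C)c1 | intermediate
5 | resorcinol | Oc1cccc(O)c1 | starting material
6 | 1,3-bis(methoxymethoxy)benzene | COCOc1cccc(OCOC)c1 | intermediate
7 | prenyl bromide (1-bromo-3-methylbut-2-ene) | CC(C)=CCBr | starting material
8 | 2,6-bis(methoxymethoxy)phenyllithium | [Li]c1c(OCOC)cccc1OCOC | intermediate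
9 | 1,3-bis(methoxymethoxy)-2-(3-methylbut-2-en-1-yl)benzene | COCOc1cccc(OCOC)c1CC=C(C)C | intermediate
10 | 2,4-bis(methoxymethoxy)-3-(3-methylbut-2-en-1-yl)phenyllithium | [Li]c1ccc(OCOC)c(CC=C(C)C)c1OCOC | intermediate
11 | 1-iodo-2,4-bis(methoxymethoxy)-3-(3-methylbut-2-en-1-yl)benzene | COCOc1ccc(I)c(OCOC)c1CC=C(C)C | intermediate
12 | 4-iodo-2-(3-methylbut-2-en-1-yl)benzene-1,3-diol | Oc1ccc(I)c(O)c1CC=C(C)C | intermediate
13 | 7-hydroxy-5-methoxy-2H-chromene-8-carbaldehyde | COc1cc(O)c(C=O)c2OCC=Cc12 | intermediate
14 | (6aR,11aR)-3,9-dihydroxy-1-methoxy-10-(3-methylbut-2-en-1-yl)-6a,11a-dihydro-6H-benzofuro[3,2-c]chromene-4-carbaldehyde | COc1cc(O)c(C=O)c2c1[C@@H]1Oc3c(CC=C(C)C)c(O)ccc3[C@@H]1CO2 | intermediate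
15 | (3R)-3-[2,4-dihydroxy-3-(3-methylbut-2-en-1-yl)phenyl]-7-hydroxy-5-methoxy-3,4-dihydro-2H-chromene-8-carbaldehyde | COc1cc(O)c(C=O)c2c1C[C@H](c1ccc(O)c(CC=C(C)C)c1O)CO2 | target

## Step count and risks
Total step count: 7. Longest linear sequence: 5 (steps 3, 4, 5, 6, 7).

**Step 6** is the most likely to fail. The face selectivity of the insertion is untested. The salicylaldehyde unit of 13 could also be arylated at the formyl C–H, and the gold residue has to be tolerated by palladium. The fallback sets out from 4 and 12. Both stages are run using PPh3 in place of the chiral ligand to give the racemic cis-pterocarpan F1. This is isomerised by p-TsOH in warm toluene to the achiral 2'-hydroxyisoflav-3-ene F2. A chiral phosphoric acid (TRIP, antipode chosen to give (3R)-15) then protonates C4, so that the ortho-quinone methide of ring B is reduced at C3 by the Hantzsch ester. The stereocentre then comes from an organocatalytic transfer hydrogenation instead of the palladium step. The route is rejoined at 15.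

**Step 7** is the second risk. The formyl group slows the ionisation, and the quinone methide can tautomerise to the isoflav-3-ene, which would erode the configuration at C3. The fallback sets out from 14. The quinone methide is trapped by thiophenol (catalytic (PhO)2P(O)OH, CH2Cl2, rt) as the (3R)-4-phenylsulfanyl isoflavan F3. The sulfur is then removed by a radical chain ((Me3Si)3SiH, AIBN, toluene, 80 °C), which leaves the aldehyde, the alkene and C3 alone. The route is rejoined at 15.

**Step 5** is the third risk. The benzylic, allylic CH2 of the prenyl group can be deprotonated in competition with the ring. The electron-rich iodoresorcinol can also lose iodine in acid. The fallback sets out from 6. NBS gives 1-bromo-2,4-bis(methoxymethoxy)benzene F4. LiTMP removes the proton between the two acetal oxygens, and 7 then gives 1-bromo-2,4-bis(methoxymethoxy)-3-(3-methylbut-2-en-1-yl)benzene F5. Bromine–lithium exchange by n-BuLi at −78 °C, which is far faster than any deprotonation, delivers the aryllithium. The route is rejoined at 10.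

## Further compounds
F1 | step 6 | racemate of 14, that is 14 plus its (6aS,11aS) mirror image (mirror image shown) | COc1cc(O)c(C=O)c2c1[C@H]1Oc3c(CC=C(C)C)c(O)ccc3[C@H]1CO2
F2 | step 6 | 3-[2,4-dihydroxy-3-(3-methylbut-2-en-1-yl)phenyl]-7-hydroxy-5-methoxy-2H-chromene-8-carbaldehyde | COc1cc(O)c(C=O)c2c1C=C(CO2)c1ccc(O)c(CC=C(C)C)c1O
F3 | step 7 | (3R)-3-[2,4-dihydroxy-3-(3-methylbut-2-en-1-yl)phenyl]-7-hydroxy-5-methoxy-4-(phenylsulfanyl)-3,4-dihydro-2H-chromene-8-carbaldehyde (mixture at C4) | COc1cc(O)c(C=O)c2c1C(Sc1ccccc1)[C@H](c1ccc(O)c(CC=C(C)C)c1O)CO2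
F4 | step 5 | 1-bromo-2,4-bis(methoxymethoxy)benzene | COCOc1ccc(Br)c(OCOC)c1
F5 | step 5 | 1-bromo-2,4-bis(methoxymethoxy)-3-(3-methylbut-2-en-1-yl)benzene | COCOc1ccc(Br)c(OCOC)c1CC=C(C)C
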